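Numbering used throughout (avarane): C1–C10 are the decalin carbons, C11 the methylidene carbon on C4, C12, C13 and C14 the methyl groups on C5, C8 and C9, C15 the benzylic carbon, and C16–C21 the arene with oxygen on C17 (ortho to C16) and C20. β is the face of C12.

## The problem

20-O-Acetylneoavarol (21) is a trans-fused decalin with an exocyclic C4=C11 alkene, whose C9 carries a methylene-linked hydroquinone acetylated only at O20, the oxygen remote from C15. Four contiguous stereocentres (C5, C10, C9, C8) must be set, two of them quaternary. C12 and C14 are 1,3-diaxial on the β face, H10 is α, and C13 is equatorial. C5 and C10 define the trans ring fusion and have to be set absolutely. Once they exist, a chair-like closure of ring B can place C13 equatorial and let the axial C12 methyl decide which C9 substituent becomes axial, so C5/C10 can control C8 and C9. The exocyclic alkene migrates into the ring (C3=C4) under acid, the free hydroquinone is easily oxidised to the quinone, and the aryl acetate does not survive bases, ylides or hydrides. The alkene therefore has to come late, the acetate last, and O20 must be told apart from O17. The enabling feature is that C12 and H10 are trans across C5–C10. This is the geometry of an (E)-2-methyl-2-enal whose formyl carbon is C6 and whose β-substituent is C9. C1–C4 with oxygen on C4 is a 1-oxygenated butadiene, so ring A is a Diels–Alder adduct. C9 can enter as the inner carbon of a styrene (C9=C15) that later accepts C8.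

## Retrosynthesis

**O20–acetyl bond.** Target 21 is cut to neoavarol 20. Putting the ester on last keeps it away from every basic or reducing step. The neighbouring option, two different phenol protecting groups carried from the start, costs extra steps and must still end with a deprotection next to the acid-sensitive alkene. The forward step has to discriminate O20 from O17, which sits beside the neopentyl-like C15.

**Two O–CH3 bonds and C4=C11.** Diol 20 is cut to the dimethyl ether 17, and 17 to ketone 16 by a Wittig disconnection of C4=C11. Methyl ethers are the only phenol protection that is inert to every step before; their removal must be non-acidic. Creating the alkene from the C4 carbonyl only after all hydrogenations and the radical step removes any conflict with reductions.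

**C4 oxidation level.** Ketone 16 is traced through alcohol 15 to silyl ether 14. The C4 oxygen stays masked until ring B is closed. A free C4 ketone earlier would sit β to the C6 aldehyde (deformylation risk), and later would compete with the C8 ketone in reduction.

**C8–C9 bond (ring B).** Decalin 14 is cut to the secondary iodide 13. The neighbouring cuts are C9–C15 (benzylation of a decalone enolate) or C9–C14; both need a preformed decalin with extra oxygen at C8 that must afterwards be turned into the methyl group. The chosen cut uses the styrene already present, creates C8 and C9 in one step, and has C13, C14 and C15 at their final oxidation level. The forward step must close 6-exo through a chair, with the C8 radical adding to C9 faster than it is reduced.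

**C6=C7 and redox adjustment.** Iodide 13 comes from alcohol 12 and ketone 11. Ketone 11 comes from 10 by saturating C2=C3, 10 from enone 9 by conjugate reduction, and 9 from aldehyde 7 and phosphonate 8 by a Horner–Wadsworth–Emmons cut at C6=C7. The three carbons C7, C8 and C13 thus arrive in one reagent. C2=C3 is removed before the radical step so that the C8 radical cannot close onto C3.

**C4–C5 and C1–C10 (ring A).** Adduct 7 is cut to dienal 4 and silyloxydiene 6. This single cut removes a ring, two skeletal bonds and three stereocentres, and it leaves two achiral, conjugated, acyclic components. The forward reaction must be enantioface-selective, endo-selective, regioselective, and selective for the enal double bond over the styrene.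

**Components.** Dienal 4 comes from 2,5-dimethoxybenzaldehyde 1 by two Wittig homologations with the formyl ylide 2 through enal 3. Each one adds a C(CH3)=CH unit with (E) geometry. Diene 6 is the silyl dienol ether of crotonaldehyde 5.

## Roads not taken

**Alternative 1:** Both rings are cut at once (C9–C10 and C4–C5). The precursor is the acyclic benzylated β-keto ester A2, which carries an (E)-trisubstituted alkene, a terminal alkyne and an 8-phenylmenthyl ester (auxiliary enantiomer chosen to deliver the drawn configuration of A1). Mn(OAc)3 (trivalent manganese) in ethanol would oxidise A2 to the C9 radical, which adds 6-endo to C10. The resulting tertiary C5 radical adds 6-exo-dig to C4, and the vinyl radical takes hydrogen from the solvent, giving the trans-decalin keto ester A1 with the exocyclic alkene already in place.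
- Merits: two rings, both quaternary carbons, the aryl arm and the methylidene group come from one step on a chain made by simple alkylations. In bond-forming economy this is better than the chosen plan.
- Weak points: the absolute configuration rests on a stoichiometric auxiliary shielding a fully substituted radical. After the cascade C14 is an ester and C8 a ketone. Reducing a neopentyl ester to a methyl group takes about three steps. Converting C8=O into the β-methyl group by methylenation and hydrogenation cannot be done while C4=C11 is present, so the alkene delivered by the cascade would have to be masked or remade.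
- Comparison: the chosen plan sets against this a catalytic source of absolute configuration, methyl groups that are methyl groups from the start, and an alkene made only after the last reduction.

**Alternative 2:** The C9–C14 bond is cut. The precursor is the bicyclic allylic (bromomethyl)dimethylsilyl ether A4 with a C9=C10 alkene. With Bu3SnH and AIBN the α-silyl radical adds 5-exo to C9, and the C10 radical is reduced from the α face to give the oxasilolane-fused trans-decalin A3.
- Merits: the tether forces C14 syn to O8, so C9 is set with certainty. That is firmer than the rotamer preference that step 10 of the chosen plan relies on.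
- Weak points: C10 is set by intermolecular hydrogen transfer to a tertiary radical, which is not enforced. The C–Si bond must be protodesilylated. The C8 oxygen must then become the methyl group (oxidation, methylenation, face-selective hydrogenation). A4 already requires an enantioenriched decalin with the C5 centre, the tetrasubstituted alkene and the C8 carbinol.
- Comparison: the key step makes one C–C bond, and about five steps follow it before the level of 14 is reached. The chosen plan closes ring B and sets C8 and C9 in one step, at the price of a less certain C9 outcome, for which a fallback is given.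

**Alternative 3:** The arene is cut (three C–C bonds). The decalin propargyl compound A6 and the carbene complex A7, (CO)5Cr=C(OCH3)CH=CH2, would react by alkyne insertion, CO insertion and electrocyclisation (Dötz benzannulation) to give the mono-methyl ether A5, with the phenol next to C16.
- Merits: the two oxygens are differentiated by construction, which the chosen plan does not achieve; it relies on a steric bias in the last step.
- Weak points: the differentiation is the wrong way round for this target, since the free phenol is O17 and the methylated one is O20. Protection of O17, demethylation beside the exocyclic alkene, acetylation and deprotection would follow. A6 must already contain all four stereocentres and the alkene, so the benzannulation leaves the hard part of the problem untouched, and chromium is used stoichiometrically.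
- Comparison: the chosen plan sets against this a key step that itself builds the stereochemical core, and a protect–differentiate fallback for the acetylation.

Key step: step 4

Assumption: alcohol 12 and iodide 13 are carried as mixtures of C8 epimers, because C8 becomes a planar radical in step 10 and both epimers converge.

## Route

Step 1
Reactants: 1 2,5-dimethoxybenzaldehyde; 2 2-(triphenylphosphoranylidene)propanal
Product: 3 (E)-3-(2,5-dimethoxyphenyl)-2-methylprop-2-enal
Conditions: PhMe, 110 °C
Reagents that add atoms: none
Why: Wittig olefination with a formyl-stabilised ylide, which is reversible in the addition step and gives the (E)-enal; the conjugated product is less electrophilic than 1, so a second addition is slow.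

Step 2
Reactants: 3 (E)-3-(2,5-dimethoxyphenyl)-2-methylprop-2-enal; 2 2-(triphenylphosphoranylidene)propanal
Product: 4 (2E,4E)-5-(2,5-dimethoxyphenyl)-2,4-dimethylpenta-2,4-dienal
Conditions: PhMe, 110 °C, prolonged
Reagents that add atoms: none
Why: Second Wittig homologation with the same stabilised ylide; (E) geometry of the new C5=C10 bond follows from thermodynamic control, and this geometry later becomes the trans ring fusion.

Step 3
Reactants: 5 (E)-but-2-enal (crotonaldehyde)
Product: 6 (E)-1-(tert-butyldimethylsilyloxy)buta-1,3-diene
Conditions: TBSOTf, Et3N, Et2O, 0 °C to rt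
Reagents that add atoms: tert-butyldimethylsilyl trifluoromethanesulfonate, CC(C)(C)[Si](C)(C)OS(=O)(=O)C(F)(F)F
Why: O-silylation of the enal followed by γ-deprotonation (silyl dienol ether formation); the extended oxocarbenium ion gives mainly the (E)-dienol ether, the only isomer that reacts readily as a diene.

Step 4
Reactants: 4 (2E,4E)-5-(2,5-dimethoxyphenyl)-2,4-dimethylpenta-2,4-dienal; 6 (E)-1-(tert-butyldimethylsilyloxy)buta-1,3-diene
Product: 7 (1S,2R,6S)-2-(tert-butyldimethylsilyloxy)-6-[(E)-1-(2,5-dimethoxyphenyl)prop-1-en-2-yl]-1-methylcyclohex-3-ene-1-carbaldehyde (4α-OTBS, 5β-CH3, 5α-CHO, 10α-H)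
Conditions: (S)-B-(o-tolyl)oxazaborolidine from (S)-α,α-diphenylprolinol (20 mol%), HN(SO2CF3)2 (18 mol%), CH2Cl2, −78 to −40 °C
Reagents that add atoms: none
Why: The protonated oxazaborolidine binds the formyl oxygen of 4 (boron syn to the formyl hydrogen, which contacts the ring oxygen), lowering the LUMO of the s-trans C5=C10 enal while one phenyl group covers its rear face; diene 6 then adds to the open face in a concerted, asynchronous, suprafacial [4+2] cycloaddition that forms C1–C10 and C4–C5 and closes the six-membered ring A. The closest known reaction type is the Diels–Alder reaction of 2-methyl-2-enals with 1-oxygenated butadienes under acid-activated chiral oxazaborolidine catalysis, which creates a formyl-bearing quaternary carbon. C5 is set by the catalyst: on the usual pre-transition-state model for 2-substituted enals the (S)-catalyst exposes the Re face of C5, and the antipodal catalyst is equally available should the sense prove reversed for this extended enal. C10 follows from C5 because addition is suprafacial across the (E)-alkene, so C6 and the C9 arm stay trans. C4 follows from the endo orientation of the formyl group toward the (E)-diene, which places the silyloxy group cis to the formyl group. Regiochemistry is secured by the diene, whose unsubstituted terminus has the larger HOMO coefficient and bonds to the β-carbon C10, leaving the oxygen-bearing terminus to bond to C5. Site selectivity is secured by formyl coordination next to C5=C10 and by the lower reactivity of the trisubstituted, aryl-conjugated C9=C15 bond, which is kept as the later radical acceptor.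

Step 5
Reactants: 7 Diels–Alder adduct (aldehyde); 8 dimethyl (2-oxopropyl)phosphonate
Product: 9 (E)-enone: 7 with the formyl group replaced by (E)-CH=CH–C(O)CH3 (C6=C7, C8=O, C13)
Conditions: NaH, THF, 0 °C to 50 °C
Reagents that add atoms: none
Why: Horner–Wadsworth–Emmons olefination; the aldehyde has no α-hydrogen, so it can neither enolise nor epimerise, and the stabilised phosphonate anion gives the (E)-enone even at a neopentyl carbonyl.

Step 6
Reactants: 9 (E)-enone
Product: 10 methyl ketone: 4-[ring A]-butan-2-one with C6–C7 saturated, C2=C3 and styrene intact
Conditions: [(Ph3P)CuH]6 (0.4 equiv), H2O (2 equiv), PhH, rt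
Reagents that add atoms: none
Why: Conjugate reduction by a phosphine-stabilised copper hydride, which delivers hydride only to the β-carbon of an enone and leaves isolated alkenes, the styrene and the silyl ether untouched.

Step 7
Reactants: 10 methyl ketone with C2=C3
Product: 11 methyl ketone with saturated ring A (4α-OTBS, 5β-CH3, 10α-H; styrene intact)
Conditions: H2 (1–3 atm), RhCl(PPh3)3 (10 mol%), PhH, rt
Reagents that add atoms: none
Why: Homogeneous hydrogenation with RhCl(PPh3)3 reduces cis-disubstituted alkenes far faster than trisubstituted ones, so the ring alkene is saturated while the hindered β,β-disubstituted styrene remains; this removes the only other alkene the C8 radical could attack.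

Step 8
Reactants: 11 methyl ketone with saturated ring A
Product: 12 secondary alcohol at C8 (both C8 epimers)
Conditions: NaBH4, MeOH, 0 °C
Reagents that add atoms: none
Why: Borohydride reduction of an unhindered methyl ketone; the configuration at C8 is irrelevant at this stage.

Step 9
Reactants: 12 secondary alcohol at C8
Product: 13 secondary iodide at C8 (both C8 epimers)
Conditions: I2, PPh3, imidazole, CH2Cl2, 0 °C to rt
Reagents that add atoms: iodine, II
Why: Appel-type iodination through the alkoxyphosphonium salt with SN2 displacement by iodide; the conditions are neutral enough for the silyl ether and the electron-rich styrene.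

Step 10
Reactants: 13 secondary iodide at C8
Product: 14 trans-decalin: 4α-(tert-butyldimethylsilyloxy)-9α-(2,5-dimethoxybenzyl)-5β,8β,9β-trimethyl-trans-decalin (10α-H)
Conditions: Bu3SnH (1.3 equiv, syringe pump), AIBN (0.2 equiv), PhH (0.01 M), 80 °C
Reagents that add atoms: none
Why: Tin-hydride-mediated 6-exo-trig cyclisation of a secondary alkyl radical onto a styrene; the gain of a benzylic radical at C15 directs attack to C9, and Bu3SnH then reduces that radical. Closure should go through a chair on the ring A conformer with C6 and the C9 arm both equatorial: C13 pseudo-equatorial gives 8β-CH3, and the alkene rotamer with H10 eclipsing C9=C15 keeps the aryl-bearing C15 equatorial and C14 axial, which is the natural C9 configuration. High dilution and slow hydride addition hold back direct reduction of the C8 radical.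

Step 11
Reactants: 14 trans-decalin silyl ether
Product: 15 4α-alcohol
Conditions: Bu4NF, THF, 50 °C
Reagents that add atoms: none
Why: Fluoride cleavage of the Si–O bond; warming is needed for an axial ether beside a quaternary carbon, and nothing else in the molecule is fluoride-sensitive.

Step 12
Reactants: 15 4α-alcohol
Product: 16 C4 ketone
Conditions: Dess–Martin periodinane, CH2Cl2, rt
Reagents that add atoms: none
Why: Hypervalent-iodine oxidation of a hindered secondary alcohol under neutral conditions; the dimethoxyarene is not oxidised and C5 is quaternary, so no stereocentre is at risk.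

Step 13
Reactants: 16 C4 ketone
Product: 17 neoavarol dimethyl ether
Conditions: Ph3PCH3Br, KOt-Bu, PhMe, 90 °C
Reagents that add atoms: methyltriphenylphosphonium bromide, C[P+](c1ccccc1)(c1ccccc1)c1ccccc1.[Br-]
Why: Wittig methylenation with the salt-free ylide at elevated temperature, the standard answer to ketones flanked by a quaternary carbon; the only enolisable position (C3) is a methylene group, so enolisation costs no stereochemistry.

Step 14
Reactants: 17 neoavarol dimethyl ether
Product: 20 neoavarol, via neoavarol 20-O-methyl ether 18 (not isolated), via neoavarol 17-O-methyl ether 19 (not isolated)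
Conditions: n-BuSH, n-BuLi, HMPA, 0 °C; then 17, 110 °C; aq. HCl work-up under argon
Reagents that add atoms: none
Why: SN2 demethylation of aryl methyl ethers by a thiolate in a dipolar aprotic solvent; the conditions are strongly nucleophilic but non-acidic, so the exocyclic alkene cannot migrate, and both mono-ethers converge on the diol.

Step 15
Reactants: 20 neoavarol
Product: 21 20-O-acetylneoavarol, 4-hydroxy-3-{[(1R,2S,4aS,8aS)-1,2,4a-trimethyl-5-methylidenedecahydronaphthalen-1-yl]methyl}phenyl acetate
Conditions: Ac2O (1.05 equiv), pyridine, CH2Cl2, −20 °C
Reagents that add atoms: acetic anhydride, CC(=O)OC(C)=O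
Why: Kinetically controlled mono-acylation of a 2-substituted hydroquinone; O17 is shielded by the ortho CH2 group attached to the quaternary C9, so the unhindered O20 should react first with a limiting amount of anhydride at low temperature.

## Compound list

1 | 2,5-dimethoxybenzaldehyde | COc1ccc(OC)c(C=O)c1 | starting material
2 | 2-(triphenylphosphoranylidene)propanal | CC(C=O)=P(c1ccccc1)(c1ccccc1)c1ccccc1 | starting material
3 | (E)-3-(2,5-dimethoxyphenyl)-2-methylprop-2-enal | O=C/C(C)=C/c1cc(OC)ccc1OC | intermediate
4 | (2E,4E)-5-(2,5-dimethoxyphenyl)-2,4-dimethylpenta-2,4-dienal | O=C/C(C)=C/C(C)=C/c1cc(OC)ccc1OC | intermediate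
5 | (E)-but-2-enal (crotonaldehyde) | C/C=C/C=O | starting material
6 | (E)-1-(tert-butyldimethylsilyloxy)buta-1,3-diene | C=C/C=C/O[Si](C)(C)C(C)(C)C | intermediate
7 | (1S,2R,6S)-2-(tert-butyldimethylsilyloxy)-6-[(E)-1-(2,5-dimethoxyphenyl)prop-1-en-2-yl]-1-methylcyclohex-3-ene-1-carbaldehyde | CC(C)(C)[Si](C)(C)O[C@@H]1C=CC[C@@H](/C(C)=C/c2cc(OC)ccc2OC)[C@]1(C)C=O | intermediate
8 | dimethyl (2-oxopropyl)phosphonate | CC(=O)CP(=O)(OC)OC | starting material
9 | (E)-4-[ring A of 7]-but-3-en-2-one (formyl group of 7 replaced by (E)-CH=CH–C(O)CH3) | CC(C)(C)[Si](C)(C)O[C@@H]1C=CC[C@@H](/C(C)=C/c2cc(OC)ccc2OC)[C@]1(C)/C=C/C(C)=O | intermediate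
10 | 4-[ring A of 7]-butan-2-one (C6–C7 saturated, C2=C3 present) | CC(C)(C)[Si](C)(C)O[C@@H]1C=CC[C@@H](/C(C)=C/c2cc(OC)ccc2OC)[C@]1(C)CCC(C)=O | intermediate
11 | 4-[saturated ring A]-butan-2-one (4α-OTBS, 5β-CH3, 10α-H, (E)-styrene) | CC(C)(C)[Si](C)(C)O[C@@H]1CCC[C@@H](/C(C)=C/c2cc(OC)ccc2OC)[C@]1(C)CCC(C)=O | intermediate
12 | 4-[saturated ring A]-butan-2-ol (C8 epimers) | CC(C)(C)[Si](C)(C)O[C@@H]1CCC[C@@H](/C(C)=C/c2cc(OC)ccc2OC)[C@]1(C)CCC(C)O | intermediate
13 | 3-iodobutyl compound (C8 epimers) | CC(C)(C)[Si](C)(C)O[C@@H]1CCC[C@@H](/C(C)=C/c2cc(OC)ccc2OC)[C@]1(C)CCC(C)I | intermediate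
14 | 4α-(tert-butyldimethylsilyloxy)-9α-(2,5-dimethoxybenzyl)-5β,8β,9β-trimethyl-trans-decalin (10α-H) | CC(C)(C)[Si](C)(C)O[C@@H]1CCC[C@H]2[C@](C)(Cc3cc(OC)ccc3OC)[C@@H](C)CC[C@]12C | intermediate
15 | 4α-hydroxy analogue of 14 | O[C@@H]1CCC[C@H]2[C@](C)(Cc3cc(OC)ccc3OC)[C@@H](C)CC[C@]12C | intermediate
16 | 4-oxo analogue (9α-(2,5-dimethoxybenzyl)-5β,8β,9β-trimethyl-trans-decalin-4-one) | O=C1CCC[C@H]2[C@](C)(Cc3cc(OC)ccc3OC)[C@@H](C)CC[C@]12C | intermediate
17 | neoavarol dimethyl ether | C=C1CCC[C@H]2[C@](C)(Cc3cc(OC)ccc3OC)[C@@H](C)CC[C@]12C | intermediate
18 | neoavarol 20-O-methyl ether (17-OH free) | C=C1CCC[C@H]2[C@](C)(Cc3cc(OC)ccc3O)[C@@H](C)CC[C@]12C | intermediate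
19 | neoavarol 17-O-methyl ether (20-OH free) | C=C1CCC[C@H]2[C@](C)(Cc3cc(O)ccc3OC)[C@@H](C)CC[C@]12C | intermediate
20 | neoavarol | C=C1CCC[C@H]2[C@](C)(Cc3cc(O)ccc3O)[C@@H](C)CC[C@]12C | intermediate
21 | 20-O-acetylneoavarol | C=C1CCC[C@H]2[C@](C)(Cc3cc(OC(C)=O)ccc3O)[C@@H](C)CC[C@]12C | target

## Step count and least certain steps

Total: 15 steps. Longest linear sequence: 14 steps (1 to 21 through steps 1, 2 and 4–15); the diene branch adds step 3.

**Step 4 (key step).** The β-branched, cross-conjugated enal is a sluggish dienophile. The acid catalyst may desilylate or oligomerise the dienol ether before cycloaddition occurs, and the extended dienal may bind in more than one conformation, which would erode enantioface control. Fallback: the same cycloaddition of 4 and 6 is promoted by the achiral Lewis acid Me2AlCl (CH2Cl2, −78 °C), which should give 7 together with its enantiomer, ent-7 F1. Condensation of the mixture with (1R,2R)-N,N'-dimethyl-1,2-diphenylethane-1,2-diamine (molecular sieves, CH2Cl2) converts the two aldehydes into the diastereomeric imidazolidine of 7 F2 and the imidazolidine of ent-7 F3. These are separated by chromatography, and hydrolysis of F2 on wet silica with dilute acetic acid returns 7, where the route continues.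

**Step 10.** The secondary C8 radical must add to a fully substituted styrene carbon. Direct reduction by the tin hydride, or a 1,5-hydrogen shift from the allylic C10–H, may outrun ring closure, and rotamer control at C9 may be incomplete. Fallback: ketone 11 is treated with SmI2 (divalent samarium), HMPA and t-BuOH in THF. Ketyl formation is reversible, and the benzylic radical is reduced onward, so the closure should be driven to the tertiary alcohol, the 8-hydroxy decalin F4. Dehydration with methyl N-(triethylammoniosulfonyl)carbamate gives the 8(13)-methylidene decalin F5 together with its 7-ene isomer F6. Hydrogenation of both (H2, PtO2, EtOAc) from the α face, away from the axial C12 and C14 methyl groups, should give the 8β-methyl compound 14, where the route continues.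

**Step 7.** The ring alkene lies between a silyloxy carbon and a quaternary centre, and hydrogenation may be too slow. Forcing it may start to saturate the styrene needed in step 10. Fallback: the ring alkene is carried through ring closure and hydrogenated only when the styrene has been consumed. Ketone 10 is reduced (NaBH4) to the alcohol with C2=C3 F7, converted (I2, PPh3, imidazole) into the iodide with C2=C3 F8, and cyclised (Bu3SnH, AIBN) to the 2-ene decalin F9. Hydrogenation (H2, 10% Pd/C, EtOAc) then gives 14.

**Step 14.** The second demethylation is slow on an electron-rich phenoxide, so conversion may stall at the mono-ethers, and the dianion of the hydroquinone may oxidise in air during work-up. Fallback: 17 is oxidised with (NH4)2Ce(NO3)6 (tetravalent cerium) in MeCN/H2O at 0 °C to the quinone, neoavarone F10, and this is reduced with aqueous Na2S2O4 to 20.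

**Step 15.** Acyl transfer may not distinguish the two phenols well enough, giving the 17-acetate and the diacetate beside 21. Fallback: 20 is silylated at both oxygens (TBSCl, imidazole, DMF) to the bis-silyl ether F11. The unhindered O20 silyl group is removed selectively (K2CO3, MeOH, 0 °C) to give the 17-O-silyl phenol F12; the regioisomer can be separated and resilylated. Acetylation (Ac2O, pyridine) gives the 17-O-silyl 20-acetate F13, and buffered fluoride (HF·pyridine, THF, 0 °C) releases 21.

## Further compounds

F1 | step 4 | ent-7, (1R,2S,6R)-enantiomer of 7 | CC(C)(C)[Si](C)(C)O[C@H]1C=CC[C@H](/C(C)=C/c2cc(OC)ccc2OC)[C@@]1(C)C=O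
F2 | step 4 | (4R,5R)-1,3-dimethyl-4,5-diphenylimidazolidine of 7 | CC(C)(C)[Si](C)(C)O[C@@H]1C=CC[C@@H](/C(C)=C/c2cc(OC)ccc2OC)[C@]1(C)C1N(C)[C@H](c2ccccc2)[C@@H](c2ccccc2)N1C
F3 | step 4 | (4R,5R)-1,3-dimethyl-4,5-diphenylimidazolidine of ent-7 | CC(C)(C)[Si](C)(C)O[C@H]1C=CC[C@H](/C(C)=C/c2cc(OC)ccc2OC)[C@@]1(C)C1N(C)[C@H](c2ccccc2)[C@@H](c2ccccc2)N1C
F4 | step 10 | 8-hydroxy analogue of 14 (tertiary alcohol, C8 epimers) | CC(C)(C)[Si](C)(C)O[C@@H]1CCC[C@H]2[C@](C)(Cc3cc(OC)ccc3OC)C(C)(O)CC[C@]12C
F5 | step 10 | 8(13)-methylidene analogue of 14 | CC(C)(C)[Si](C)(C)O[C@@H]1CCC[C@H]2[C@](C)(Cc3cc(OC)ccc3OC)C(=C)CC[C@]12C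
F6 | step 10 | 7-ene analogue of 14 | CC(C)(C)[Si](C)(C)O[C@@H]1CCC[C@H]2[C@](C)(Cc3cc(OC)ccc3OC)C(C)=CC[C@]12C
F7 | step 7 | alcohol 12 retaining C2=C3 (C8 epimers) | CC(C)(C)[Si](C)(C)O[C@@H]1C=CC[C@@H](/C(C)=C/c2cc(OC)ccc2OC)[C@]1(C)CCC(C)O
F8 | step 7 | iodide 13 retaining C2=C3 (C8 epimers) | CC(C)(C)[Si](C)(C)O[C@@H]1C=CC[C@@H](/C(C)=C/c2cc(OC)ccc2OC)[C@]1(C)CCC(C)I
F9 | step 7 | 2-ene analogue of 14 | CC(C)(C)[Si](C)(C)O[C@@H]1C=CC[C@H]2[C@](C)(Cc3cc(OC)ccc3OC)[C@@H](C)CC[C@]12C
F10 | step 14 | neoavarone (quinone) | C=C1CCC[C@H]2[C@](C)(CC3=CC(=O)C=CC3=O)[C@@H](C)CC[C@]12C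
F11 | step 15 | neoavarol bis(tert-butyldimethylsilyl) ether | C=C1CCC[C@H]2[C@](C)(Cc3cc(O[Si](C)(C)C(C)(C)C)ccc3O[Si](C)(C)C(C)(C)C)[C@@H](C)CC[C@]12C
F12 | step 15 | neoavarol 17-O-(tert-butyldimethylsilyl) ether | C=C1CCC[C@H]2[C@](C)(Cc3cc(O)ccc3O[Si](C)(C)C(C)(C)C)[C@@H](C)CC[C@]12C
F13 | step 15 | 20-O-acetyl-17-O-(tert-butyldimethylsilyl)neoavarol | C=C1CCC[C@H]2[C@](C)(Cc3cc(OC(C)=O)ccc3O[Si](C)(C)C(C)(C)C)[C@@H](C)CC[C@]12C
A1 | alternative 1 | trans-decalin keto 8-phenylmenthyl ester with C4 exocyclic methylene (configuration of the auxiliary not encoded in the SMILES of A1 and A2) | C=C1CCC[C@H]2[C@](C(=O)OC3CC(C)CCC3C(C)(C)c3ccccc3)(Cc3cc(OC)ccc3OC)C(=O)CC[C@]12C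
A2 | alternative 1 | acyclic benzylated β-keto 8-phenylmenthyl ester with (E)-alkene and terminal alkyne | C#CCCC/C=C(C)/CCC(=O)C(Cc1cc(OC)ccc1OC)C(=O)OC1CC(C)CCC1C(C)(C)c1ccccc1
A3 | alternative 2 | trans-decalin fused to the oxasilolane bridging C8 and C9 (C4 dioxolane) | O1CCOC12CCC[C@H]3[C@]4(C[Si](C)(C)O[C@H]4CC[C@]23C)Cc5cc(OC)ccc5OC
A4 | alternative 2 | (bromomethyl)dimethylsilyl ether of the 8β-hydroxy-9(10)-ene decalin (C4 dioxolane) | O1CCOC12CCCC3=C(Cc4cc(OC)ccc4OC)[C@@H](O[Si](C)(C)CBr)CC[C@]23C
A5 | alternative 3 | neoavarol mono-methyl ether (17-OH free, 20-OCH3) | C=C1CCC[C@H]2[C@](C)(Cc3cc(OC)ccc3O)[C@@H](C)CC[C@]12C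
A6 | alternative 3 | 9α-propargyl-5β,8β,9β-trimethyl-4-methylidene-trans-decalin | C=C1CCC[C@H]2[C@](C)(CC#C)[C@@H](C)CC[C@]12C
A7 | alternative 3 | pentacarbonyl[methoxy(vinyl)carbene]chromium | COC(C=C)=[Cr](=C=O)(=C=O)(=C=O)(=C=O)=C=O
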